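**Retrosynthetic overview**
- The last bond made is the ester C–O of the oxiranylmethyl (R)-2-methylbutanoate. Before it, the oxirane is closed by Sharpless epoxidation of a 2-aryl allylic alcohol. It is the only ring formed; the benzene ring is bought.
- Both aryl-side esters are in place before the ring is made: the aryl angelate (Yamaguchi) and the benzylic (R)-2-methylbutanoate (lipase, phenol left free). No free phenol ever sits next to the epoxide.
- The aryl–C(=CH2) bond comes from Suzuki coupling of methyl 4-bromo-3-hydroxybenzoate with a 2-borylallyl silyl ether made from 2-bromoprop-2-en-1-ol; the benzoate is then reduced to CH2OH.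
- (R)-2-Methylbutanoic acid comes from tiglic acid by Ru-catalysed asymmetric hydrogenation, which sets the first stereocentre.

Assumption: the SMILES is read as R at the oxirane carbon, R at both 2-methylbutanoyl α-carbons and Z (angelate) at the enoate; tiglic acid, angelic acid, 2-bromoprop-2-en-1-ol and methyl 4-bromo-3-hydroxybenzoate are taken as catalogue compounds.

**Route**

Step 1
Reactants: 1 tiglic acid [(2E)-2-methylbut-2-enoic acid]
Product: 2 (2R)-2-methylbutanoic acid
Conditions: H2 (4 atm), Ru(OAc)2[(R)-H8-BINAP] (0.5 mol%), MeOH, 20 °C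
Reagents that add atoms: none
Why: Asymmetric hydrogenation (Noyori type) of the chelating enoic acid on the chiral Ru–bisphosphine sets the α-stereocentre as R (about 97% ee expected with the R ligand), confirmed by the negative optical rotation of the product before use.

Step 2
Reactants: 3 2-bromoprop-2-en-1-ol
Product: 4 [(2-bromoprop-2-en-1-yl)oxy](tert-butyl)dimethylsilane
Conditions: TBSCl, imidazole, CH2Cl2, 0 °C to rt
Reagents that add atoms: tert-butyldimethylsilyl chloride, CC(C)(C)[Si](C)(C)Cl
Why: Imidazole-promoted silylation masks the allylic OH so that it can later be told apart from the benzylic OH.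

Step 3
Reactants: 4 [(2-bromoprop-2-en-1-yl)oxy](tert-butyl)dimethylsilane
Product: 5 tert-butyldimethyl{[2-(4,4,5,5-tetramethyl-1,3,2-dioxaborolan-2-yl)prop-2-en-1-yl]oxy}silane
Conditions: B2pin2, PdCl2(PPh3)2 (3 mol%), PPh3 (6 mol%), KOPh, toluene, 50 °C
Reagents that add atoms: bis(pinacolato)diboron, CC1(C)OB(OC1(C)C)B1OC(C)(C)C(C)(C)O1
Why: Miyaura borylation of the alkenyl bromide (oxidative addition to zerovalent palladium, then transmetalation from the phenoxide-activated diboron) gives the α-substituted vinyl boronate without touching the silyl ether.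

Step 4
Reactants: 6 methyl 4-bromo-3-hydroxybenzoate; 5 tert-butyldimethyl{[2-(4,4,5,5-tetramethyl-1,3,2-dioxaborolan-2-yl)prop-2-en-1-yl]oxy}silane
Product: 7 methyl 4-{3-[(tert-butyldimethylsilyl)oxy]prop-1-en-2-yl}-3-hydroxybenzoate
Conditions: PdCl2(dppf) (5 mol%), K3PO4, 1,4-dioxane/H2O (5:1), 80 °C
Reagents that add atoms: none
Why: Suzuki–Miyaura cross-coupling of the ester-activated aryl bromide with the vinyl boronate forms the aryl–C(sp2) bond, and the free phenol is tolerated as its phenoxide.

Step 5
Reactants: 7 methyl 4-{3-[(tert-butyldimethylsilyl)oxy]prop-1-en-2-yl}-3-hydroxybenzoate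
Product: 9 2-{3-[(tert-butyldimethylsilyl)oxy]prop-1-en-2-yl}-5-(hydroxymethyl)phenol, via aldehyde 8 (not isolated)
Conditions: iBu2AlH (4 equiv), THF, −78 to 0 °C; aq. potassium sodium tartrate (KNaC4H4O6)
Reagents that add atoms: none
Why: Hydride reduction of the benzoate through the aldehyde to the benzylic alcohol (one extra equivalent is spent on the phenol) leaves the silyl ether and the alkene untouched.

Step 6
Reactants: 9 2-{3-[(tert-butyldimethylsilyl)oxy]prop-1-en-2-yl}-5-(hydroxymethyl)phenol; 2 (2R)-2-methylbutanoic acid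
Product: 10 4-{3-[(tert-butyldimethylsilyl)oxy]prop-1-en-2-yl}-3-hydroxybenzyl (2R)-2-methylbutanoate
Conditions: 2 (2 equiv), lipase (Candida antarctica lipase B, immobilised), 4 Å molecular sieves, toluene, 45 °C
Reagents that add atoms: none
Why: Lipase-catalysed esterification (a serine hydrolase run in the synthetic direction, water taken up by the sieves) acylates only the primary benzylic OH and not the phenol, and this lipase is reported to take the R acid faster than its enantiomer, so no protecting group is needed and configurational purity is not lost.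

Step 7
Reactants: 10 4-{3-[(tert-butyldimethylsilyl)oxy]prop-1-en-2-yl}-3-hydroxybenzyl (2R)-2-methylbutanoate; 11 angelic acid [(2Z)-2-methylbut-2-enoic acid]
Product: 13 2-{3-[(tert-butyldimethylsilyl)oxy]prop-1-en-2-yl}-5-({[(2R)-2-methylbutanoyl]oxy}methyl)phenyl (2Z)-2-methylbut-2-enoate, via mixed anhydride 12 (not isolated)
Conditions: 11, 2,4,6-trichlorobenzoyl chloride, Et3N, toluene, rt; then 10, Et3N, rt to 40 °C
Reagents that add atoms: 2,4,6-trichlorobenzoyl chloride, O=C(Cl)c1c(Cl)cc(Cl)cc1Cl (its atoms are held in 12 only)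
Why: Yamaguchi esterification, in which the phenoxide attacks the unhindered angeloyl carbonyl of the mixed anhydride; leaving out a nucleophilic catalyst keeps the Z alkene from isomerising to the tiglate.

Step 8
Reactants: 13 2-{3-[(tert-butyldimethylsilyl)oxy]prop-1-en-2-yl}-5-({[(2R)-2-methylbutanoyl]oxy}methyl)phenyl (2Z)-2-methylbut-2-enoate
Product: 14 2-(3-hydroxyprop-1-en-2-yl)-5-({[(2R)-2-methylbutanoyl]oxy}methyl)phenyl (2Z)-2-methylbut-2-enoate
Conditions: HF·pyridine, pyridine, THF, 0 °C to rt
Reagents that add atoms: none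
Why: Buffered fluoride desilylation cleaves the primary silyl ether, while the aryl and alkyl esters survive the non-basic medium.

Step 9
Reactants: 14 2-(3-hydroxyprop-1-en-2-yl)-5-({[(2R)-2-methylbutanoyl]oxy}methyl)phenyl (2Z)-2-methylbut-2-enoate
Product: 15 2-[(2S)-2-(hydroxymethyl)oxiran-2-yl]-5-({[(2R)-2-methylbutanoyl]oxy}methyl)phenyl (2Z)-2-methylbut-2-enoate
Conditions: t-BuOOH, Ti(OiPr)4 (10 mol%), L-(+)-diisopropyl tartrate (12 mol%), 4 Å molecular sieves, CH2Cl2, −20 °C; aq. Na2SO4 work-up (no hydroxide wash)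
Reagents that add atoms: tert-butyl hydroperoxide, CC(C)(C)OO
Why: Sharpless asymmetric epoxidation, in which the Ti–tartrate complex delivers oxygen to the face that gives (2S,3S)-epoxides from E allylic alcohols and (S)-2-methylglycidol from methallyl alcohol, here the S epoxy alcohol; the electron-poor angelate alkene has no directing hydroxyl and is left alone.

Step 10
Reactants: 15 2-[(2S)-2-(hydroxymethyl)oxiran-2-yl]-5-({[(2R)-2-methylbutanoyl]oxy}methyl)phenyl (2Z)-2-methylbut-2-enoate; 2 (2R)-2-methylbutanoic acid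
Product: 17 2-[(2R)-2-({[(2R)-2-methylbutanoyl]oxy}methyl)oxiran-2-yl]-5-({[(2R)-2-methylbutanoyl]oxy}methyl)phenyl (2Z)-2-methylbut-2-enoate (target), via O-acylisourea 16 (not isolated)
Conditions: N,N'-diisopropylcarbodiimide, 4-(dimethylamino)pyridine (20 mol%), CH2Cl2, 0 °C to rt
Reagents that add atoms: N,N'-diisopropylcarbodiimide, CC(C)N=C=NC(C)C (its atoms are held in 16 only)
Why: Steglich esterification of the primary epoxy alcohol under near-neutral conditions neither opens the benzylic epoxide nor epimerises the acid; the oxirane descriptor changes from S to R only because the CIP priorities change, not the geometry.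

**Compound list**

1 | tiglic acid, (2E)-2-methylbut-2-enoic acid | C/C=C(\C)C(=O)O | starting material
2 | (2R)-2-methylbutanoic acid | CC[C@@H](C)C(=O)O | intermediate
3 | 2-bromoprop-2-en-1-ol | OCC(Br)=C | starting material
4 | [(2-bromoprop-2-en-1-yl)oxy](tert-butyl)dimethylsilane | C=C(Br)CO[Si](C)(C)C(C)(C)C | intermediate
5 | tert-butyldimethyl{[2-(4,4,5,5-tetramethyl-1,3,2-dioxaborolan-2-yl)prop-2-en-1-yl]oxy}silane | C=C(CO[Si](C)(C)C(C)(C)C)B1OC(C)(C)C(C)(C)O1 | intermediate
6 | methyl 4-bromo-3-hydroxybenzoate | COC(=O)c1ccc(Br)c(O)c1 | starting material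
7 | methyl 4-{3-[(tert-butyldimethylsilyl)oxy]prop-1-en-2-yl}-3-hydroxybenzoate | COC(=O)c1ccc(C(=C)CO[Si](C)(C)C(C)(C)C)c(O)c1 | intermediate
8 | 4-{3-[(tert-butyldimethylsilyl)oxy]prop-1-en-2-yl}-3-hydroxybenzaldehyde (formed in the flask, not isolated) | O=Cc1ccc(C(=C)CO[Si](C)(C)C(C)(C)C)c(O)c1 | intermediate
9 | 2-{3-[(tert-butyldimethylsilyl)oxy]prop-1-en-2-yl}-5-(hydroxymethyl)phenol | OCc1ccc(C(=C)CO[Si](C)(C)C(C)(C)C)c(O)c1 | intermediate
10 | 4-{3-[(tert-butyldimethylsilyl)oxy]prop-1-en-2-yl}-3-hydroxybenzyl (2R)-2-methylbutanoate | CC[C@@H](C)C(=O)OCc1ccc(C(=C)CO[Si](C)(C)C(C)(C)C)c(O)c1 | intermediate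
11 | angelic acid, (2Z)-2-methylbut-2-enoic acid | C/C=C(/C)C(=O)O | starting material
12 | (2Z)-2-methylbut-2-enoic 2,4,6-trichlorobenzoic anhydride (formed in the flask, not isolated) | C/C=C(/C)C(=O)OC(=O)c1c(Cl)cc(Cl)cc1Cl | intermediate
13 | 2-{3-[(tert-butyldimethylsilyl)oxy]prop-1-en-2-yl}-5-({[(2R)-2-methylbutanoyl]oxy}methyl)phenyl (2Z)-2-methylbut-2-enoate | C/C=C(/C)C(=O)Oc1cc(COC(=O)[C@H](C)CC)ccc1C(=C)CO[Si](C)(C)C(C)(C)C | intermediate
14 | 2-(3-hydroxyprop-1-en-2-yl)-5-({[(2R)-2-methylbutanoyl]oxy}methyl)phenyl (2Z)-2-methylbut-2-enoate | C/C=C(/C)C(=O)Oc1cc(COC(=O)[C@H](C)CC)ccc1C(=C)CO | intermediate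
15 | 2-[(2S)-2-(hydroxymethyl)oxiran-2-yl]-5-({[(2R)-2-methylbutanoyl]oxy}methyl)phenyl (2Z)-2-methylbut-2-enoate | C/C=C(/C)C(=O)Oc1cc(COC(=O)[C@H](C)CC)ccc1[C@]1(CO)CO1 | intermediate
16 | N,N'-diisopropyl-O-[(2R)-2-methylbutanoyl]isourea (formed in the flask, not isolated) | CC[C@@H](C)C(=O)OC(=NC(C)C)NC(C)C | intermediate
17 | 2-[(2R)-2-({[(2R)-2-methylbutanoyl]oxy}methyl)oxiran-2-yl]-5-({[(2R)-2-methylbutanoyl]oxy}methyl)phenyl (2Z)-2-methylbut-2-enoate | C/C=C(/C)C(=O)Oc1cc(COC(=O)[C@H](C)CC)ccc1[C@]1(COC(=O)[C@H](C)CC)CO1 | target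

**Step count and risks**

Total step count: 10. Longest linear sequence: 9 steps (3 → 4 → 5 → 7 → 9 → 10 → 13 → 14 → 15 → 17; step 1 supplies acid 2 on a side branch).

The three steps most likely to fail:

Step 9 (asymmetric epoxidation). 2-Aryl allylic alcohols can give only moderate ee, and the Lewis-acidic titanium may open the benzylic epoxide or move the angeloyl group onto the allylic oxygen. The fallback sets out from 14 and comes back to the route at 17. Alcohol 14 is first esterified with 2 (N,N'-diisopropylcarbodiimide, catalytic 4-(dimethylamino)pyridine, CH2Cl2, 0 °C) to give the allylic bis-(R)-2-methylbutanoate alkene F1. Its 1,1-disubstituted alkene is then epoxidised with dimethyldioxirane in acetone at −20 °C, which leaves the electron-poor angelate alkene alone and uses no Lewis acid. The two epoxide epimers are diastereomers because both acyl groups are R, and preparative HPLC separates them to give 17, at the cost of up to half the material.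

Step 7 (angeloylation). The activated angeloyl group can isomerise to the tiglate, and the ortho-substituted phenol is hindered. The fallback sets out from 10 and comes back at 13. Phenol 10 is esterified with 2-(diphenoxyphosphoryl)propanoic acid (N,N'-diisopropylcarbodiimide, catalytic 4-(dimethylamino)pyridine, CH2Cl2) to give the aryl 2-(diphenoxyphosphoryl)propanoate F2, an inconsequential mixture of epimers at the phosphonate carbon. An Ando-type Z-selective Horner–Wadsworth–Emmons olefination with acetaldehyde (NaH, THF, −78 °C) then builds the Z trisubstituted alkene directly on the intact aryl ester and gives 13.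

Step 6 (lipase esterification). The α-branched free acid may acylate the enzyme too slowly. The fallback sets out from 9 and comes back at 10. Both hydroxyl groups of 9 are acylated with 2 (2.5 equiv, N,N'-diisopropylcarbodiimide, catalytic 4-(dimethylamino)pyridine, CH2Cl2) to give the aryl benzyl bis-(R)-2-methylbutanoate F3. The same lipase is then used in the opposite direction: butanolysis (n-butanol, methyl tert-butyl ether, 30 °C) removes only the activated aryl ester and returns 10.

**Further compounds**

F1 | step 9 | 2-(3-{[(2R)-2-methylbutanoyl]oxy}prop-1-en-2-yl)-5-({[(2R)-2-methylbutanoyl]oxy}methyl)phenyl (2Z)-2-methylbut-2-enoate | C/C=C(/C)C(=O)Oc1cc(COC(=O)[C@H](C)CC)ccc1C(=C)COC(=O)[C@H](C)CC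
F2 | step 7 | 2-{3-[(tert-butyldimethylsilyl)oxy]prop-1-en-2-yl}-5-({[(2R)-2-methylbutanoyl]oxy}methyl)phenyl 2-(diphenoxyphosphoryl)propanoate (both epimers at the phosphonate carbon) | CC(C(=O)Oc1cc(COC(=O)[C@H](C)CC)ccc1C(=C)CO[Si](C)(C)C(C)(C)C)P(=O)(Oc1ccccc1)Oc1ccccc1
F3 | step 6 | 2-{3-[(tert-butyldimethylsilyl)oxy]prop-1-en-2-yl}-5-({[(2R)-2-methylbutanoyl]oxy}methyl)phenyl (2R)-2-methylbutanoate | CC[C@@H](C)C(=O)Oc1cc(COC(=O)[C@H](C)CC)ccc1C(=C)CO[Si](C)(C)C(C)(C)C
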